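**Plan**
- Retrosynthetic cuts, in order: C4–C4a (intramolecular Friedel–Crafts acylation, closes ring C), O1–C2 (Mitsunobu ether bond), C2–C3 (Roskamp homologation of the ring B aldehyde), and the aryl–CH2 bond of the side chain (Negishi coupling).
- Forward: ring B aldehyde → beta-keto allyl ester → (R)-carbinol; ring A phenol is built separately from a bromocatechol aldehyde; the two are joined at O1–C2, the carboxylic acid is freed, ring C closes last onto ring A, and all O-protecting groups then leave in one operation.
- Enabling feature: in the 2,3,5-tris(allyloxy)phenyl ether, C4a of ring A is the only unsubstituted carbon ortho to O1 and is activated ortho by O5 and para by O7, so the C4 acyl carbon can reach and attack only that position.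
- Stereochemistry: C2 is set once, as the (R)-alcohol, by asymmetric transfer hydrogenation of the aryl ketone with the (R,R)-TsDPEN ruthenium catalyst, and is inverted to (S) in the Mitsunobu etherification; no later step touches it.

Key step: step 13

Remark on the chemistry: it is assumed that the isolated 1,1-disubstituted alkene tolerates brief contact with two equivalents of dilute CF3CO2H in CH2Cl2 at or below 0 °C; allyl diazoacetate is treated as a reagent that has to be prepared (step 4).

**Route**

Step 1
Reactants: 1 3-bromo-4-hydroxybenzaldehyde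
Product: 2 2-bromo-4-formylphenyl acetate
Conditions: Ac2O, pyridine, CH2Cl2, 0 °C to rt
Reagents that add atoms: acetic anhydride, CC(=O)OC(C)=O
Why: Acetylation of the phenol (nucleophilic acyl substitution) masks the acidic OH for the organozinc coupling and installs the electron-withdrawing 4'-O-acyl group that later keeps the benzylic C2–O bond from ionising.

Step 2
Reactants: 3 4-bromo-2-methylbut-1-ene
Product: 4 (3-methylbut-3-enyl)zinc bromide (used as a titrated THF solution)
Conditions: Zn dust (activated with 1,2-dibromoethane and Me3SiCl), LiCl, THF, 50 °C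
Reagents that add atoms: zinc, [Zn]
Why: Oxidative insertion of LiCl-activated zinc into a primary alkyl bromide is the standard entry to functionalised alkylzinc halides, and the resulting homoallylic C–Zn bond is stable as a THF solution.

Step 3
Reactants: 2 2-bromo-4-formylphenyl acetate; 4 (3-methylbut-3-enyl)zinc bromide
Product: 5 4-formyl-2-(3-methylbut-3-enyl)phenyl acetate
Conditions: Pd(OAc)2 (2 mol %), SPhos (4 mol %), THF, rt to 40 °C
Reagents that add atoms: none
Why: Negishi cross-coupling (oxidative addition of the aryl bromide to zerovalent palladium generated from Pd(OAc)2 and SPhos, transmetalation from zinc, reductive elimination) joins the sp3 carbon to ring B faster than beta-hydride elimination can intervene, and alkylzinc halides do not add to the aldehyde or attack the aryl acetate.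

Step 4
Reactants: 6 allyl bromoacetate
Product: 7 allyl diazoacetate
Conditions: TsNHNHTs (2 equiv), DBU (5 equiv), THF, 0 °C
Reagents that add atoms: N,N'-ditosylhydrazine, Cc1ccc(cc1)S(=O)(=O)NNS(=O)(=O)c1ccc(C)cc1
Why: Diazo ester synthesis from a bromoacetate: N-alkylation of N,N'-ditosylhydrazine followed by DBU-induced loss of two sulfinate groups gives the diazoacetate without diazo-transfer reagents.

Step 5
Reactants: 5 4-formyl-2-(3-methylbut-3-enyl)phenyl acetate; 7 allyl diazoacetate
Product: 8 allyl 3-[4-acetoxy-3-(3-methylbut-3-enyl)phenyl]-3-oxopropanoate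
Conditions: SnCl2 (10 mol %), CH2Cl2, rt
Reagents that add atoms: none
Why: Roskamp reaction: the SnCl2-activated aldehyde is attacked by the diazo carbon and a 1,2-hydride shift with loss of N2 gives the beta-keto ester directly, under conditions too mild to touch the alkene, the aryl acetate or the allyl ester.

Step 6
Reactants: 8 allyl 3-[4-acetoxy-3-(3-methylbut-3-enyl)phenyl]-3-oxopropanoate
Product: 9 allyl (3R)-3-[4-acetoxy-3-(3-methylbut-3-enyl)phenyl]-3-hydroxypropanoate
Conditions: RuCl[(R,R)-TsDPEN](p-cymene) (1 mol %), HCO2H/Et3N (5:2), DMF, 35 °C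
Reagents that add atoms: none
Why: Noyori–Ikariya asymmetric transfer hydrogenation of an aryl ketone: the hydride formed from RuCl[(R,R)-TsDPEN](p-cymene) and formate is delivered in an outer-sphere six-membered transition state in which ring B is held against the cymene ligand, which fixes the (R) configuration at the future C2, and no H2 or borane is present to reduce the alkenes.

Step 7
Reactants: 10 3-bromo-4,5-dihydroxybenzaldehyde
Product: 11 3,4-bis(allyloxy)-5-bromobenzaldehyde
Conditions: allyl bromide (2.5 equiv), K2CO3, DMF, 60 °C
Reagents that add atoms: allyl bromide, C=CCBr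
Why: Williamson ether synthesis on both catechol hydroxyls; allyl is chosen because zerovalent palladium removes it at the end without acid, strong base or hydrogen, all of which the side-chain alkene or C2 would not tolerate.

Step 8
Reactants: 11 3,4-bis(allyloxy)-5-bromobenzaldehyde
Product: 13 3,4-bis(allyloxy)-5-bromophenol, via aryl formate 12 (not isolated)
Conditions: mCPBA (1.3 equiv), CH2Cl2, 0 °C to rt; aq NaHCO3 wash; then K2CO3 (cat.), MeOH, rt
Reagents that add atoms: 3-chloroperoxybenzoic acid, OOC(=O)c1cccc(Cl)c1
Why: Dakin-type oxidation by the Baeyer–Villiger route: the para-allyloxy group makes the aryl group migrate to give formate 12, which is methanolysed to the phenol, while the monosubstituted allyl ether alkenes are epoxidised far more slowly than the electron-rich aldehyde is oxidised.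

Step 9
Reactants: 13 3,4-bis(allyloxy)-5-bromophenol
Product: 14 1-bromo-2,3,5-tris(allyloxy)benzene
Conditions: allyl bromide (1.3 equiv), K2CO3, DMF, 50 °C
Reagents that add atoms: allyl bromide, C=CCBr
Why: Williamson ether synthesis on the newly formed phenol completes the three allyl ethers that will become O5, O7 and O8 of ring A.

Step 10
Reactants: 14 1-bromo-2,3,5-tris(allyloxy)benzene
Product: 17 2,3,5-tris(allyloxy)phenol, via aryllithium 15 (not isolated), via lithium aryltrimethoxyborate 16 (not isolated)
Conditions: n-BuLi, THF, −78 °C; B(OMe)3, −78 to 0 °C; then AcOH, 30% H2O2, 0 °C to rt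
Reagents that add atoms: hydrogen peroxide, OO
Why: Bromine–lithium exchange at −78 °C (below the temperature at which ortho-allyloxy aryllithiums cyclise), trapping with B(OMe)3 and oxidative 1,2-migration of the aryl group from boron to oxygen convert C–Br into C–OH at the carbon that will carry O1.

Step 11
Reactants: 9 allyl (3R)-3-[4-acetoxy-3-(3-methylbut-3-enyl)phenyl]-3-hydroxypropanoate; 17 2,3,5-tris(allyloxy)phenol
Product: 18 allyl (3S)-3-[4-acetoxy-3-(3-methylbut-3-enyl)phenyl]-3-[2,3,5-tris(allyloxy)phenoxy]propanoate
Conditions: PPh3, DIAD, toluene, 0 °C to rt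
Reagents that add atoms: none
Why: Mitsunobu etherification: the (R)-alcohol is activated as its alkoxyphosphonium salt and displaced by the phenoxide of 17 in an SN2 step with inversion to the (S)-aryl ether, the electron-poor acetoxy-substituted ring B disfavouring any carbocation pathway that would erode the configuration.

Step 12
Reactants: 18 allyl (3S)-3-[4-acetoxy-3-(3-methylbut-3-enyl)phenyl]-3-[2,3,5-tris(allyloxy)phenoxy]propanoate
Product: 19 (3S)-3-[4-acetoxy-3-(3-methylbut-3-enyl)phenyl]-3-[2,3,5-tris(allyloxy)phenoxy]propanoic acid
Conditions: Pd(PPh3)4 (3 mol %), PPh3 (6 mol %), potassium 2-ethylhexanoate (1.1 equiv), EtOAc/CH2Cl2, 0 °C to rt; then cold 0.5 M HCl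
Reagents that add atoms: none
Why: Tsuji–Trost deallylation by allyl transfer to a carboxylate: Pd(PPh3)4 (zerovalent palladium) ionises the allyl carboxylate far faster than an allyl aryl ether, and because the only allyl acceptor offered is a carboxylate, net transfer from the much more basic aryloxides is thermodynamically uphill, so the ring A allyl ethers and the aryl acetate persist under base-free conditions that also avoid beta-elimination of the aryloxy group.

Step 13
Reactants: 19 (3S)-3-[4-acetoxy-3-(3-methylbut-3-enyl)phenyl]-3-[2,3,5-tris(allyloxy)phenoxy]propanoic acid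
Product: 21 (2S)-2-[4-acetoxy-3-(3-methylbut-3-enyl)phenyl]-5,7,8-tris(allyloxy)chroman-4-one, via acyl trifluoroacetate 20 (not isolated)
Conditions: (CF3CO)2O (1.2 equiv), CH2Cl2 (0.05 M), −20 to 0 °C; cold aq NaHCO3 quench
Reagents that add atoms: none
Why: (CF3CO)2O turns the acid into the acyl trifluoroacetate 20, C4a of ring A attacks its carbonyl carbon, and the Wheland intermediate loses its proton to trifluoroacetate, so the C4–C4a bond forms as an intramolecular Friedel–Crafts acylation. The closest known reaction type is the anhydride- or acid-mediated closure of 3-aryloxypropanoic acids to chroman-4-ones. Ring C closes in 6-exo-trig mode, the arene carbon adding to the anhydride C=O held in reach by the O1–C2–C3 tether. No stereocentre is created; C2 is carried through unchanged provided its benzylic C–O bond does not ionise, which the electron-withdrawing 4'-acetoxy group, the absence of any Lewis acid and the low temperature are meant to ensure. Regioselectivity is imposed by the substrate, since C4a is the only unsubstituted carbon ortho to O1 and the other free position (C6) cannot reach the acyl carbon, while the ortho O5 and para O7 donors make C4a nucleophilic enough for this weak electrophile. The two equivalents of CF3CO2H released stay dilute and cold and are quenched with NaHCO3 before they can add to the 1,1-disubstituted alkene, and the allyl ethers and the aryl acetate are inert to these conditions.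

Step 14
Reactants: 21 (2S)-2-[4-acetoxy-3-(3-methylbut-3-enyl)phenyl]-5,7,8-tris(allyloxy)chroman-4-one
Product: 22 (2S)-5,7,8-trihydroxy-2-[4-hydroxy-3-(3-methylbut-3-enyl)phenyl]chroman-4-one
Conditions: Pd(PPh3)4 (10 mol %), morpholine (15 equiv), degassed THF, rt, under argon; pH 5 phosphate buffer work-up
Reagents that add atoms: none
Why: Tsuji–Trost deallylation of the three aryl allyl ethers (Pd(PPh3)4, zerovalent palladium, gives pi-allyl complexes that morpholine captures irreversibly) combined with aminolysis of the aryl acetate by the same amine unmasks all four phenols without acid, hydride or hydrogen, leaving the side-chain alkene and C2 untouched.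

**Compound list**

1 | 3-bromo-4-hydroxybenzaldehyde | O=Cc1ccc(O)c(Br)c1 | starting material
2 | 2-bromo-4-formylphenyl acetate | CC(=O)Oc1ccc(C=O)cc1Br | intermediate
3 | 4-bromo-2-methylbut-1-ene | C=C(C)CCBr | starting material
4 | (3-methylbut-3-enyl)zinc bromide | C=C(C)CC[Zn]Br | intermediate
5 | 4-formyl-2-(3-methylbut-3-enyl)phenyl acetate | C=C(C)CCc1cc(C=O)ccc1OC(C)=O | intermediate
6 | allyl bromoacetate | C=CCOC(=O)CBr | starting material
7 | allyl diazoacetate | C=CCOC(=O)C=[N+]=[N-] | intermediate
8 | allyl 3-[4-acetoxy-3-(3-methylbut-3-enyl)phenyl]-3-oxopropanoate | C=C(C)CCc1cc(C(=O)CC(=O)OCC=C)ccc1OC(C)=O | intermediate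
9 | allyl (3R)-3-[4-acetoxy-3-(3-methylbut-3-enyl)phenyl]-3-hydroxypropanoate | C=C(C)CCc1cc([C@H](O)CC(=O)OCC=C)ccc1OC(C)=O | intermediate
10 | 3-bromo-4,5-dihydroxybenzaldehyde | O=Cc1cc(O)c(O)c(Br)c1 | starting material
11 | 3,4-bis(allyloxy)-5-bromobenzaldehyde | O=Cc1cc(OCC=C)c(OCC=C)c(Br)c1 | intermediate
12 | 3,4-bis(allyloxy)-5-bromophenyl formate | O=COc1cc(OCC=C)c(OCC=C)c(Br)c1 | intermediate
13 | 3,4-bis(allyloxy)-5-bromophenol | Oc1cc(OCC=C)c(OCC=C)c(Br)c1 | intermediate
14 | 1-bromo-2,3,5-tris(allyloxy)benzene | C=CCOc1cc(OCC=C)c(OCC=C)c(Br)c1 | intermediate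
15 | [2,3,5-tris(allyloxy)phenyl]lithium | [Li]c1cc(OCC=C)cc(OCC=C)c1OCC=C | intermediate
16 | lithium trimethoxy[2,3,5-tris(allyloxy)phenyl]borate | [Li+].CO[B-](OC)(OC)c1cc(OCC=C)cc(OCC=C)c1OCC=C | intermediate
17 | 2,3,5-tris(allyloxy)phenol | Oc1cc(OCC=C)cc(OCC=C)c1OCC=C | intermediate
18 | allyl (3S)-3-[4-acetoxy-3-(3-methylbut-3-enyl)phenyl]-3-[2,3,5-tris(allyloxy)phenoxy]propanoate | C=C(C)CCc1cc([C@@H](Oc2cc(OCC=C)cc(OCC=C)c2OCC=C)CC(=O)OCC=C)ccc1OC(C)=O | intermediate
19 | (3S)-3-[4-acetoxy-3-(3-methylbut-3-enyl)phenyl]-3-[2,3,5-tris(allyloxy)phenoxy]propanoic acid | C=C(C)CCc1cc([C@@H](Oc2cc(OCC=C)cc(OCC=C)c2OCC=C)CC(=O)O)ccc1OC(C)=O | intermediate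
20 | mixed anhydride of acid 19 and trifluoroacetic acid (acyl trifluoroacetate, 3S) | C=C(C)CCc1cc([C@@H](Oc2cc(OCC=C)cc(OCC=C)c2OCC=C)CC(=O)OC(=O)C(F)(F)F)ccc1OC(C)=O | intermediate
21 | (2S)-2-[4-acetoxy-3-(3-methylbut-3-enyl)phenyl]-5,7,8-tris(allyloxy)chroman-4-one | C=C(C)CCc1cc([C@@H]2CC(=O)c3c(OCC=C)cc(OCC=C)c(OCC=C)c3O2)ccc1OC(C)=O | intermediate
22 | (2S)-5,7,8-trihydroxy-2-[4-hydroxy-3-(3-methylbut-3-enyl)phenyl]chroman-4-one | C=C(C)CCc1cc([C@@H]2CC(=O)c3c(O)cc(O)c(O)c3O2)ccc1O | target

**Summary**

Total step count: 14 (steps 2 and 4 prepare reagents off the main line).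
Longest linear sequence: 8 steps (1 → 2 → 5 → 8 → 9 → 18 → 19 → 21 → 22; the ring A branch 10 → 11 → 13 → 14 → 17 → 18 → 22 is equally long).

**Steps most likely to fail**

1. Step 13 (ring closure). The acyl trifluoroacetate may be too weak an electrophile without added acid. Forcing the reaction risks ionisation of the benzylic C2–O bond (racemisation or elimination to the cinnamic acid) or protonation of the side-chain alkene. The fallback keeps the same bond formation but changes the electrophile and removes free acid. It sets out from 19, which is converted with 1-chloro-N,N,2-trimethylprop-1-en-1-amine in CH2Cl2 into the acid chloride F1 under neutral conditions, so that no HCl is released. F1 is then treated at −78 °C with AgOSO2CF3 in the presence of 2,6-di-tert-butyl-4-methylpyridine. Precipitation of silver chloride gives the acyl triflate F2, a much stronger acylating agent that should close ring C at low temperature while the hindered base takes up the triflic acid. The route is rejoined at 21.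

2. Step 11 (Mitsunobu etherification). The activated beta-hydroxy ester may dehydrate to the cinnamate, or substitution may leak through a benzylic cation and lose inversion fidelity. The fallback makes the O1–C2 bond by lactone opening instead. It sets out from 9, whose allyl ester is removed first (Pd(PPh3)4, potassium 2-ethylhexanoate, then dilute HCl) to give the hydroxy acid F3. Carboxyl activation (PhSO2Cl, pyridine, 0 °C) closes F3 with retention at the carbinol carbon to the beta-lactone F4. The sodium salt of 17 (NaH, THF/DMF, 0 °C, one equivalent to limit acetyl transfer) then opens F4 at the benzylic carbon by alkyl–oxygen cleavage with inversion, the known mode for phenoxides and beta-lactones. Acidification gives 19, where the route is rejoined; step 12 is bypassed as well.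

3. Step 12 (selective ester deallylation). An aryl allyl ether of ring A may ionise alongside the allyl ester, leading to loss or migration of allyl groups. The fallback carries the carboxyl as a phenacyl ester, which is orthogonal to every allyl group. It sets out from 9 and passes through the hydroxy acid F3 described under the previous fallback, where the allyl ester is cleaved before any aryl allyl ether is present. Alkylation of the carboxylate with phenacyl bromide (KHCO3, DMF, rt) gives the phenacyl hydroxy ester F5. Mitsunobu coupling with 17 (PPh3, DIAD, toluene) gives the phenacyl aryloxy ester F6 with inversion. Reductive cleavage with Zn dust in AcOH/THF at rt then liberates 19, where the route is rejoined.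

**Further compounds**

F1 | step 13 | (3S)-3-[4-acetoxy-3-(3-methylbut-3-enyl)phenyl]-3-[2,3,5-tris(allyloxy)phenoxy]propanoyl chloride | C=C(C)CCc1cc([C@@H](Oc2cc(OCC=C)cc(OCC=C)c2OCC=C)CC(=O)Cl)ccc1OC(C)=O
F2 | step 13 | (3S)-3-[4-acetoxy-3-(3-methylbut-3-enyl)phenyl]-3-[2,3,5-tris(allyloxy)phenoxy]propanoyl trifluoromethanesulfonate | C=C(C)CCc1cc([C@@H](Oc2cc(OCC=C)cc(OCC=C)c2OCC=C)CC(=O)OS(=O)(=O)C(F)(F)F)ccc1OC(C)=O
F3 | step 11 | (3R)-3-[4-acetoxy-3-(3-methylbut-3-enyl)phenyl]-3-hydroxypropanoic acid | C=C(C)CCc1cc([C@H](O)CC(=O)O)ccc1OC(C)=O
F4 | step 11 | (4R)-4-[4-acetoxy-3-(3-methylbut-3-enyl)phenyl]oxetan-2-one | C=C(C)CCc1cc([C@H]2CC(=O)O2)ccc1OC(C)=O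
F5 | step 12 | phenacyl (3R)-3-[4-acetoxy-3-(3-methylbut-3-enyl)phenyl]-3-hydroxypropanoate | C=C(C)CCc1cc([C@H](O)CC(=O)OCC(=O)c2ccccc2)ccc1OC(C)=O
F6 | step 12 | phenacyl (3S)-3-[4-acetoxy-3-(3-methylbut-3-enyl)phenyl]-3-[2,3,5-tris(allyloxy)phenoxy]propanoate | C=C(C)CCc1cc([C@@H](Oc2cc(OCC=C)cc(OCC=C)c2OCC=C)CC(=O)OCC(=O)c2ccccc2)ccc1OC(C)=O
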